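Ring A is not brought in as a hindered benzoic acid but is built on the depside oxygen. The key step exploits the ortho pair C6 methyl/C1 carbonyl of ring A, which are the two alkyne carbons of a but-2-ynoate ester of the ring B C4 phenol, and the contiguous C2 hydroxyl, C3 carboxyl and C4 methoxyl, which with C5 map onto a silyl ketene acetal diene from a (1-methoxyethylidene)malonate. One thermal cycloaddition with aromatising loss of benzyl alcohol forms C1–C2 and C5–C6 and places all six ring A substituents. Its precursor is ring B as benzyl ether and benzyl ester carrying the ynoate, so one hydrogenolysis then liberates squamatic acid.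

Key step: step 9

Remark on the chemistry: the ketene acetal double bond of diene 14 may form as either geometric isomer; both give the same arene, so 14 is written without double-bond configuration. Cycloadduct 15 is racemic at its ketal carbon, which is lost on aromatisation. The target has no stereocentre.

Step 1
Reactants: 1 methyl 2,4-dihydroxy-3,6-dimethylbenzoate
Product: 3 2,4-dihydroxy-3,6-dimethylbenzoic acid, via 2,4-dihydroxy-3,6-dimethylbenzoylium hydrogen sulfate 2 (not isolated)
Conditions: conc. H2SO4, 0 °C to rt; then ice/H2O
Reagents that add atoms: water, O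
Why: In concentrated H2SO4 the doubly ortho-substituted, electron-rich ester should ionise by the acylium (AAC1) pathway of hindered benzoates to salt 2, which takes up water on quenching, so the ester is cleaved without the hot alkali that would decarboxylate this β-resorcylic acid.

Step 2
Reactants: 3 2,4-dihydroxy-3,6-dimethylbenzoic acid
Product: 4 benzyl 2,4-dihydroxy-3,6-dimethylbenzoate
Conditions: BnBr (1.05 equiv), KHCO3, DMF, rt
Reagents that add atoms: benzyl bromide, BrCc1ccccc1
Why: Chemoselective carboxylate O-alkylation (SN2), since KHCO3 ionises the carboxylic acid but not the phenols.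

Step 3
Reactants: 4 benzyl 2,4-dihydroxy-3,6-dimethylbenzoate
Product: 5 benzyl 2-hydroxy-3,6-dimethyl-4-(prop-2-en-1-yloxy)benzoate
Conditions: allyl bromide (1.1 equiv), K2CO3, acetone, reflux
Reagents that add atoms: allyl bromide, C=CCBr
Why: Williamson ether synthesis that should select the 4-hydroxyl, because the 2-hydroxyl is hydrogen-bonded to the ester carbonyl, less acidic and flanked by two substituents.

Step 4
Reactants: 5 benzyl 2-hydroxy-3,6-dimethyl-4-(prop-2-en-1-yloxy)benzoate
Product: 6 benzyl 2-(benzyloxy)-3,6-dimethyl-4-(prop-2-en-1-yloxy)benzoate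
Conditions: BnBr (1.5 equiv), K2CO3, DMF, 60 °C
Reagents that add atoms: benzyl bromide, BrCc1ccccc1
Why: Williamson benzylation of the one remaining, chelated phenol under more forcing conditions (polar solvent, heat, excess halide), with no other nucleophilic site left.

Step 5
Reactants: 6 benzyl 2-(benzyloxy)-3,6-dimethyl-4-(prop-2-en-1-yloxy)benzoate
Product: 7 benzyl 2-(benzyloxy)-4-hydroxy-3,6-dimethylbenzoate
Conditions: Pd(PPh3)4 (cat.), morpholine, THF, rt
Reagents that add atoms: none
Why: Tsuji–Trost type deallylation, in which zerovalent palladium ionises the aryl allyl ether to a π-allyl complex that morpholine captures, freeing only the 4-hydroxyl and leaving the benzyl ether and benzyl ester intact.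

Step 6
Reactants: 7 benzyl 2-(benzyloxy)-4-hydroxy-3,6-dimethylbenzoate; 8 but-2-ynoic acid
Product: 9 3-(benzyloxy)-4-(benzyloxycarbonyl)-2,5-dimethylphenyl but-2-ynoate
Conditions: DCC, DMAP (5 mol%), CH2Cl2, 0 °C to rt
Reagents that add atoms: none
Why: Steglich esterification of the single free phenol, which is hindered on one side only; low temperature and a small DMAP charge should limit amine-induced isomerisation of the ynoate.

Step 7
Reactants: 10 dibenzyl malonate; 11 trimethyl orthoacetate
Product: 12 dibenzyl 2-(1-methoxyethylidene)propanedioate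
Conditions: Ac2O (2.2 equiv), ZnCl2 (cat.), 120–130 °C, MeOAc distilled off
Reagents that add atoms: none
Why: Claisen-type orthoester condensation of an active methylene compound (as in the preparation of alkoxymethylenemalonates): ZnCl2 ionises the orthoester, the malonate enol adds and methanol is lost, while Ac2O traps the methanol so that the benzyl esters are not exchanged.

Step 8
Reactants: 12 dibenzyl 2-(1-methoxyethylidene)propanedioate
Product: 14 benzyl 2-[benzyloxy(trimethylsilyloxy)methylidene]-3-methoxybut-3-enoate, via lithium dienolate 13 (not isolated)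
Conditions: LiN(iPr)2, THF, −78 °C; then Me3SiCl, −78 °C to rt; LiCl filtered off from pentane under argon, used crude
Reagents that add atoms: chlorotrimethylsilane, C[Si](C)(C)Cl
Why: Vinylogous (γ) deprotonation of the alkylidene malonate by the hindered amide should give the cross-conjugated dienolate 13, which Me3SiCl silylates on oxygen to the silyl ketene acetal, the standard entry to 1-alkoxy-1-silyloxy-3-methoxy dienes.

Step 9
Reactants: 9 3-(benzyloxy)-4-(benzyloxycarbonyl)-2,5-dimethylphenyl but-2-ynoate; 14 benzyl 2-[benzyloxy(trimethylsilyloxy)methylidene]-3-methoxybut-3-enoate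
Product: 17 benzyl 2-(benzyloxy)-4-{[3-(benzyloxycarbonyl)-2-hydroxy-4-methoxy-6-methylbenzoyl]oxy}-3,6-dimethylbenzoate, via cyclohexa-1,4-diene ketal cycloadduct 15 (not isolated), via ring A trimethylsilyl ether 16 (not isolated)
Conditions: 14 (3 equiv), toluene, 120 °C, sealed tube; then 1 M HCl, THF, rt
Reagents that add atoms: none
Why: The electron-rich diene 14 and the electron-poor aryl ynoate 9 should combine in a thermal normal-demand Diels–Alder (4+2) cycloaddition, concerted but asynchronous (at the stepwise limit a Mukaiyama–Michael addition followed by closure of the allenolate α carbon onto the oxocarbenium carbon), to give ketal 15, which aromatises by 1,4-elimination of benzyl alcohol to silyl ether 16 and is desilylated by the acidic work-up. The closest known reaction type is the resorcylate synthesis from 1,3-dialkoxy-1-silyloxybutadienes and alkynoates with aromatising loss of alcohol; the 2-carboxylate on the diene lowers its reactivity, which the more electrophilic aryl ester, an excess of diene and heat are meant to offset. Ring A is closed as a six-membered carbocycle by intermolecular (4+2) annulation, the C5–C6 and C1–C2 bonds being formed in the same operation. No stereocentre remains: the ketal carbon of 15 is formed racemic and becomes the planar C2 of ring A. The selectivity needed is regiochemical, the diene CH2 having to bond to the methyl-bearing alkyne carbon; the two acetal oxygens and the 3-methoxy group put the largest HOMO coefficient on that CH2, while the ester polarises the ynoate toward attack at its β carbon, so both partners are matched. Chemoselectivity rests on the substrate design: ring B carries no free hydroxyl that could protonate the ketene acetal, and the depside ester is already in place as an unhindered ynoate ester.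

Step 10
Reactants: 17 benzyl 2-(benzyloxy)-4-{[3-(benzyloxycarbonyl)-2-hydroxy-4-methoxy-6-methylbenzoyl]oxy}-3,6-dimethylbenzoate
Product: 18 squamatic acid, 4-[(3-carboxy-2-hydroxy-4-methoxy-6-methylbenzoyl)oxy]-2-hydroxy-3,6-dimethylbenzoic acid
Conditions: H2 (1 atm), 10% Pd/C, EtOAc, rt
Reagents that add atoms: none
Why: Catalytic hydrogenolysis should cleave the benzyl ether and both benzyl esters at their benzylic C–O bonds under neutral conditions that leave the depside aryl ester, the methyl ether and the ortho-hydroxy acids untouched.

Compound list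
1 | methyl 2,4-dihydroxy-3,6-dimethylbenzoate | COC(=O)c1c(C)cc(O)c(C)c1O | starting material
2 | 2,4-dihydroxy-3,6-dimethylbenzoylium hydrogen sulfate | Cc1cc(O)c(C)c(O)c1C#[O+].OS(=O)(=O)[O-] | intermediate (not isolated)
3 | 2,4-dihydroxy-3,6-dimethylbenzoic acid | Cc1cc(O)c(C)c(O)c1C(=O)O | intermediate
4 | benzyl 2,4-dihydroxy-3,6-dimethylbenzoate | Cc1cc(O)c(C)c(O)c1C(=O)OCc1ccccc1 | intermediate
5 | benzyl 2-hydroxy-3,6-dimethyl-4-(prop-2-en-1-yloxy)benzoate | C=CCOc1cc(C)c(C(=O)OCc2ccccc2)c(O)c1C | intermediate
6 | benzyl 2-(benzyloxy)-3,6-dimethyl-4-(prop-2-en-1-yloxy)benzoate | C=CCOc1cc(C)c(C(=O)OCc2ccccc2)c(OCc2ccccc2)c1C | intermediate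
7 | benzyl 2-(benzyloxy)-4-hydroxy-3,6-dimethylbenzoate | Cc1cc(O)c(C)c(OCc2ccccc2)c1C(=O)OCc1ccccc1 | intermediate
8 | but-2-ynoic acid | CC#CC(=O)O | starting material
9 | 3-(benzyloxy)-4-(benzyloxycarbonyl)-2,5-dimethylphenyl but-2-ynoate | CC#CC(=O)Oc1cc(C)c(C(=O)OCc2ccccc2)c(OCc2ccccc2)c1C | intermediate
10 | dibenzyl malonate | O=C(CC(=O)OCc1ccccc1)OCc1ccccc1 | starting material
11 | trimethyl orthoacetate | CC(OC)(OC)OC | starting material
12 | dibenzyl 2-(1-methoxyethylidene)propanedioate | COC(C)=C(C(=O)OCc1ccccc1)C(=O)OCc1ccccc1 | intermediate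
13 | lithium 1-(benzyloxy)-2-(benzyloxycarbonyl)-3-methoxybuta-1,3-dien-1-olate | [Li+].C=C(OC)C(C(=O)OCc1ccccc1)=C([O-])OCc1ccccc1 | intermediate (not isolated)
14 | benzyl 2-[benzyloxy(trimethylsilyloxy)methylidene]-3-methoxybut-3-enoate (either ketene acetal geometry) | C=C(OC)C(C(=O)OCc1ccccc1)=C(O[Si](C)(C)C)OCc1ccccc1 | intermediate
15 | benzyl 6-(benzyloxy)-5-{[3-(benzyloxy)-4-(benzyloxycarbonyl)-2,5-dimethylphenoxy]carbonyl}-2-methoxy-4-methyl-6-(trimethylsilyloxy)cyclohexa-1,4-diene-1-carboxylate (racemic) | COC1=C(C(=O)OCc2ccccc2)C(OCc2ccccc2)(O[Si](C)(C)C)C(C(=O)Oc2cc(C)c(C(=O)OCc3ccccc3)c(OCc3ccccc3)c2C)=C(C)C1 | intermediate (not isolated)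
16 | benzyl 2-(benzyloxy)-4-{[3-(benzyloxycarbonyl)-4-methoxy-6-methyl-2-(trimethylsilyloxy)benzoyl]oxy}-3,6-dimethylbenzoate | COc1cc(C)c(C(=O)Oc2cc(C)c(C(=O)OCc3ccccc3)c(OCc3ccccc3)c2C)c(O[Si](C)(C)C)c1C(=O)OCc1ccccc1 | intermediate (not isolated)
17 | benzyl 2-(benzyloxy)-4-{[3-(benzyloxycarbonyl)-2-hydroxy-4-methoxy-6-methylbenzoyl]oxy}-3,6-dimethylbenzoate | COc1cc(C)c(C(=O)Oc2cc(C)c(C(=O)OCc3ccccc3)c(OCc3ccccc3)c2C)c(O)c1C(=O)OCc1ccccc1 | intermediate
18 | squamatic acid, 4-[(3-carboxy-2-hydroxy-4-methoxy-6-methylbenzoyl)oxy]-2-hydroxy-3,6-dimethylbenzoic acid | COc1cc(C)c(C(=O)Oc2cc(C)c(C(=O)O)c(O)c2C)c(O)c1C(=O)O | target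

Total step count: 10.
Longest linear sequence: 8 steps (steps 1 to 6, then 9 and 10, from 1). The diene branch (steps 7 and 8) joins at step 9.

Steps most likely to fail

Step 9. The ester-bearing diene is a weaker nucleophile than the parent dialkoxy silyloxy dienes and the β-methyl ynoate is only a modest dienophile. Thermal decay of the ketene acetal (silyl migration, protonolysis) or acyl transfer from the activated aryl ester may therefore outrun cycloaddition and consume the valuable ynoate 9 unproductively. The fallback inverts the order of ring construction and depside formation. Setting out from 8, esterification with tert-butyl 2,2,2-trichloroacetimidate (BF3·OEt2 cat., CH2Cl2/cyclohexane) would give tert-butyl but-2-ynoate F1. This cheap and thermally robust dienophile would be used in large excess, as co-solvent, against diene 14 at 130–140 °C, followed by the same acidic work-up, to give 3-benzyl 1-tert-butyl 2-hydroxy-4-methoxy-6-methylbenzene-1,3-dicarboxylate F2. CF3CO2H in CH2Cl2 at rt would cleave only the tert-butyl ester to 3-(benzyloxycarbonyl)-2-hydroxy-4-methoxy-6-methylbenzoic acid F3. Classical depside esterification of F3 with phenol 7 through the mixed anhydride ((CF3CO)2O, toluene, rt) would come back to the route at 17.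

Step 7. Condensation of the ketone-level orthoester may be slow, since it tends to be diverted to ketene acetal and acetate, and liberated methanol may exchange benzyl for methyl ester groups before it is trapped. The fallback sets out from 10: C-acetylation under soft enolisation (MgCl2, Et3N, AcCl, MeCN, 0 °C to rt) would give dibenzyl 2-acetylpropanedioate F4, which exists largely as its acidic enol. O-Methylation of that enol with trimethylsilyldiazomethane (toluene/MeOH, 0 °C) would come back to the route at 12, with no alcohol present at high temperature.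

Step 1. Ring sulfonation at the free C5 position or decarboxylation of the β-resorcylic acid may accompany ester cleavage in the strong acid. The fallback caps both phenols first and cleaves the ester by saponification. Setting out from 1, selective 4-O-allylation (allyl bromide, K2CO3, acetone, reflux) would give methyl 2-hydroxy-3,6-dimethyl-4-(prop-2-en-1-yloxy)benzoate F5. Benzylation of the chelated phenol (BnBr, K2CO3, DMF, 60 °C) would give methyl 2-(benzyloxy)-3,6-dimethyl-4-(prop-2-en-1-yloxy)benzoate F6. Saponification of this phenol-free hindered ester (KOH, aqueous EtOH, reflux), which has no decarboxylation pathway open, would give 2-(benzyloxy)-3,6-dimethyl-4-(prop-2-en-1-yloxy)benzoic acid F7. Carboxylate benzylation (BnBr, K2CO3, DMF) would come back to the route at 6.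

Further compounds
F1 | step 9 | tert-butyl but-2-ynoate | CC#CC(=O)OC(C)(C)C
F2 | step 9 | 3-benzyl 1-tert-butyl 2-hydroxy-4-methoxy-6-methylbenzene-1,3-dicarboxylate | COc1cc(C)c(C(=O)OC(C)(C)C)c(O)c1C(=O)OCc1ccccc1
F3 | step 9 | 3-(benzyloxycarbonyl)-2-hydroxy-4-methoxy-6-methylbenzoic acid | COc1cc(C)c(C(=O)O)c(O)c1C(=O)OCc1ccccc1
F4 | step 7 | dibenzyl 2-acetylpropanedioate | CC(=O)C(C(=O)OCc1ccccc1)C(=O)OCc1ccccc1
F5 | step 1 | methyl 2-hydroxy-3,6-dimethyl-4-(prop-2-en-1-yloxy)benzoate | C=CCOc1cc(C)c(C(=O)OC)c(O)c1C
F6 | step 1 | methyl 2-(benzyloxy)-3,6-dimethyl-4-(prop-2-en-1-yloxy)benzoate | C=CCOc1cc(C)c(C(=O)OC)c(OCc2ccccc2)c1C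
F7 | step 1 | 2-(benzyloxy)-3,6-dimethyl-4-(prop-2-en-1-yloxy)benzoic acid | C=CCOc1cc(C)c(C(=O)O)c(OCc2ccccc2)c1C
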